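Z stops below the Q charged, and by a different amount in each run, so that shortfall is reckoned here on its own.

| flask | E | X | Q | D | remark |
|---|---|---|---|---|---|
| epsilon | 17 mM | 8.5 mM | 10.2 mM | 0.34 mM | the very flask that is asked about, followed so far |
| eta | 34 mM | 8.5 mM | 10.2 mM | 0.34 mM | run made earlier |
| flask | 17 mM | 8.50 mM | 10.2 mM | 0.34 mM |  |

- epsilon (time / s: Z / %, E / %): 10.0: 29.5, 72.1; 12.0: 31.2, 66.8; 20.0: 41.5, 56.9; 25.0: 45.3, 53.6; 30.0: 47.7, 52.4; 40.0: 50.4, 48.3; 50.0: 50.7, 48.1
- eta (time / s: Z / %, E / %): 10.0: 15.4, 83.0; 12.0: 16.9, 82.8; 15.0: 20.7, 80.0; 25.0: 24.2, 75.6; 40.0: 28.9, 70.8; 60.0: 26.8, 71.3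

(readings scatter by 1 percentage point)

- apparent order in X when 5.0% of the E are converted (percent change of the rate of making Z for one percent more X charged)
- factor on the rate of making Z when 5.0% of the E are converted if Q is charged twice over

- what is bound to the catalyst counts as converted
- no earlier run changes the charge of X; that part of a forecast is a guess
- no earlier run changes the charge of Q; that part of a forecast is a guess

Taking the mean of the last two readings, Z levels off at 8.59 mM in the epsilon run and 9.47 mM in the eta run. The eta plateau stands above the 8.5 mM of X charged by 2.8 percentage points of the E charged, against a scatter of 1 point. Q, at 10.2 mM, lies above both plateaus and is taken here as the candidate limiting reagent.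

Taking Q as spent at the plateau, the epsilon readings give 0.187 as the leak ratio, the Q spent without Z per Z made. In the eta run, with twice the E, it reads 0.0772.

If the rate follows Q, Z needs no X and the leak ratio rises in step with X, the reckoning here commits to two numbers:

order in X, minus the leak's share: −0.157

factor on doubling Q: 2.11

The weak link is the first order in Q, so it is tested on the Q left, the charge less Z times one plus the leak ratio:

epsilon, 10.0 s: 0.0876 s⁻¹

epsilon, 25.0 s: 0.0906 s⁻¹

eta, 10.0 s: 0.0805 s⁻¹

The forecast reads “X is therefore limiting” and gives 0.97 (0.75 to 1.1) for the order in X and 1 (0.9 to 1.5) for the factor, so it differs from the reckoning here on both.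

The asked flask gives −0.031 for the order in X and 1.87 for the factor.

    Q + J → D + G (k = 950 L mol⁻¹ s⁻¹)
    X + D ⇌ J (K = 170 L mol⁻¹, k = 230 L mol⁻¹ s⁻¹)
    Q + L → D + Z (k = 230 L mol⁻¹ s⁻¹)
    E + D ⇌ L (K = 2000 L mol⁻¹, k = 1200 L mol⁻¹ s⁻¹)

At 2.50 min the asked flask keeps 83% of its X and 0% of its Q, with G at 1.42 mM beside a shortfall read in the epsilon run as 1.61 mM. Carried to the eta run, the epsilon leak ratio scaled down by the E charged becomes 0.0935 and puts the Z plateau at 27.4% of the E charged, where the readings stand at 28.9% and 26.8%.

All runs stem from a simulated flask for substances that don't exist, and the scatter is random.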